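**Assumption:** the sense of induction of the cobalt salen benzoate opening is taken from meso-cyclohexene oxide, where the (S,S)-ligand is taken to give the (R,R)-hydroxy benzoate. Both ligand antipodes are commercial, so the (R,R)-ligand is used instead if a test run gives the enantiomer. This assignment is from memory and unverified; the whole route is a proposal and has not been run.

## Retrosynthetic overview

1. Target ⇐ benzyl benzoate 2,3-oxide + PhCO2H: trans-1,2-opening of the arene oxide at C3, the presumed biosynthetic event. A chiral cobalt salen catalyst makes it enantioconvergent, because the arene oxide racemises through its oxepin.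
2. Arene oxide ⇐ dibromo epoxide by double dehydrobromination; the oxirane comes from peracid epoxidation of a dibromocyclohexene.
3. Dibromocyclohexene ⇐ (cyclohexa-2,5-dienyl)methyl benzoate ⇐ cyclohexa-1,4-diene + CH2O + PhCOCl in one pot.
4. Ring order: the carbocycle is bought as cyclohexa-1,4-diene; the oxirane, the only ring formed, is made in step 3, unveiled as the arene oxide in step 4 and opened in step 5.

## Route

**Step 1**
Reactants: 1 cyclohexa-1,4-diene; 2 formaldehyde (monomer, cracked from commercial paraformaldehyde); 3 benzoyl chloride
Product: 6 (cyclohexa-2,5-dien-1-yl)methyl benzoate, via cyclohexa-2,5-dien-1-yllithium 4 (not isolated), via lithium (cyclohexa-2,5-dien-1-yl)methoxide 5 (not isolated)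
Conditions: sBuLi (C4H9Li, 1.0 equiv), TMEDA (1.0 equiv), 1 (1.2 equiv), THF, −78 °C, 1 h; CH2O gas, −78 °C; then PhCOCl (1.2 equiv), −78 °C → rt
Reagents that add atoms: formaldehyde, C=O; benzoyl chloride, O=C(Cl)c1ccccc1
Why: Deprotonation of the doubly allylic CH2 gives the pentadienyl-type anion 4, which adds to formaldehyde at its central carbon (kinetic organolithium 1,2-addition, as in Birch-type cyclohexadienyl alkylations) to give the skipped-diene alkoxide 5, which is O-acylated in situ; no stereocentre arises because C1 of 6 carries two enantiotopic vinyl arms.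

**Step 2**
Reactants: 6 (cyclohexa-2,5-dien-1-yl)methyl benzoate
Product: 7 (5,6-dibromocyclohex-2-en-1-yl)methyl benzoate (racemic trans-dibromide, both C1 epimers)
Conditions: Br2 (1.0 equiv), CH2Cl2, −78 °C, dark
Reagents that add atoms: bromine, BrBr
Why: Electrophilic anti-addition of Br2 through a bromonium ion stops after one alkene because the dibromide inductively deactivates the second one; this is an addition with no co-product, and the new stereocentres are irrelevant because step 4 erases them all.

**Step 3**
Reactants: 7 (5,6-dibromocyclohex-2-en-1-yl)methyl benzoate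
Product: 8 (3,4-dibromo-7-oxabicyclo[4.1.0]heptan-2-yl)methyl benzoate (racemic diastereomer mixture)
Conditions: mCPBA (1.3 equiv), NaHCO3, CH2Cl2, 0 °C → rt
Reagents that add atoms: mCPBA (3-chloroperoxybenzoic acid), OOC(=O)c1cccc(Cl)c1
Why: Prilezhaev epoxidation of the remaining isolated cis-alkene forms the oxirane on the carbons that become C5 and C6 of the target; its facial selectivity need not be controlled, since step 4 removes the other sp3 centres and step 5 sets the final configuration.

**Step 4**
Reactants: 8 (3,4-dibromo-7-oxabicyclo[4.1.0]heptan-2-yl)methyl benzoate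
Product: 10 (7-oxabicyclo[4.1.0]hepta-2,4-dien-2-yl)methyl benzoate, via (3-bromo-7-oxabicyclo[4.1.0]hept-4-en-2-yl)methyl benzoate 9 (not isolated)
Conditions: DBU (3 equiv), nBu4NBr (10 mol %), THF, 0 °C → rt, dark; fast filtration through basic Al2O3 (Et2O, 1 % Et3N); use at once
Reagents that add atoms: none
Why: Two base-induced dehydrobrominations (E2, the second from allylic bromide 9, whose epimers are equilibrated by bromide) install the 1,3-diene beside the oxirane (Vogel-type arene oxide synthesis), giving benzyl benzoate 2,3-oxide 10, which equilibrates with its oxepin valence tautomer (oxepin-3-yl)methyl benzoate 11 by 6π electrocyclic ring opening and is therefore racemic and configurationally labile.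

**Step 5**
Reactants: 10 (7-oxabicyclo[4.1.0]hepta-2,4-dien-2-yl)methyl benzoate; 12 benzoic acid
Product: 13 [(5R,6R)-5-(benzoyloxy)-6-hydroxycyclohexa-1,3-dien-1-yl]methyl benzoate (target), via (oxepin-3-yl)methyl benzoate 11 (not isolated)
Conditions: (S,S)-N,N'-bis(3,5-di-tert-butylsalicylidene)cyclohexane-1,2-diaminocobalt (C36H52CoN2O2, divalent cobalt, 5 mol %, oxidised in situ by air to the trivalent cobalt benzoate), PhCO2H (1.1 equiv), iPr2NEt (1.0 equiv), tBuOMe, 0 °C; work-up cold on Et3N-deactivated SiO2
Reagents that add atoms: benzoic acid, OC(=O)c1ccccc1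
Why: Proposed new method: the trivalent cobalt salen benzoate acts bimetallically, one cobalt binding the oxirane oxygen of 10 while a second delivers its benzoate by backside SN2 attack at the allylic oxirane carbon remote from the CH2OBz-bearing carbon (C6 of the bicycle), so that this carbon is inverted to C5 of 13 and the untouched C–O bond becomes the C6 hydroxyl, hence the trans-(5R,6R) product with both stereocentres set in this step; only the (1R,6S)-enantiomer of 10 offers its less hindered carbon in the catalyst's preferred position, and the mismatched enantiomer is racemised continuously through oxepin 11 (6π disrotatory opening and closure, barrier below about 10 kcal/mol), which makes this a dynamic kinetic resolution, while the amine-buffered aprotic medium suppresses acid-catalysed isomerisation to phenols; the closest known reaction types are the cobalt salen-catalysed enantioselective opening of meso epoxides by benzoic acid, the hydrolytic kinetic resolution of vinyl epoxides, and the uncatalysed trans-1,2-addition of carboxylic acids to arene oxides.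

## Compound list

1 | cyclohexa-1,4-diene | C1=CCC=CC1 | starting material
2 | formaldehyde (from paraformaldehyde) | C=O | starting material
3 | benzoyl chloride | O=C(Cl)c1ccccc1 | starting material
4 | cyclohexa-2,5-dien-1-yllithium | [Li]C1C=CCC=C1 | intermediate (not isolated)
5 | lithium (cyclohexa-2,5-dien-1-yl)methoxide | [Li]OCC1C=CCC=C1 | intermediate (not isolated)
6 | (cyclohexa-2,5-dien-1-yl)methyl benzoate | O=C(OCC1C=CCC=C1)c1ccccc1 | intermediate
7 | (5,6-dibromocyclohex-2-en-1-yl)methyl benzoate (racemic trans-dibromide, both C1 epimers; stereocentres left undefined, all erased in step 4) | O=C(OCC1C=CCC(Br)C1Br)c1ccccc1 | intermediate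
8 | (3,4-dibromo-7-oxabicyclo[4.1.0]heptan-2-yl)methyl benzoate (racemic diastereomer mixture) | O=C(OCC1C(Br)C(Br)CC2OC12)c1ccccc1 | intermediate
9 | (3-bromo-7-oxabicyclo[4.1.0]hept-4-en-2-yl)methyl benzoate | O=C(OCC1C(Br)C=CC2OC12)c1ccccc1 | intermediate (not isolated)
10 | (7-oxabicyclo[4.1.0]hepta-2,4-dien-2-yl)methyl benzoate (benzyl benzoate 2,3-oxide; racemic, interconverting enantiomers) | O=C(OCC1=CC=CC2OC12)c1ccccc1 | intermediate
11 | (oxepin-3-yl)methyl benzoate (valence tautomer of 10) | O=C(OCC1=COC=CC=C1)c1ccccc1 | intermediate (not isolated)
12 | benzoic acid | OC(=O)c1ccccc1 | starting material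
13 | [(5R,6R)-5-(benzoyloxy)-6-hydroxycyclohexa-1,3-dien-1-yl]methyl benzoate | O=C(OCC1=CC=C[C@@H](OC(=O)c2ccccc2)[C@@H]1O)c1ccccc1 | target

## Step count and risks

Total steps: 5. Longest linear sequence: 5.

**Most likely to fail, 1: step 5.** The risks are aromatisation of 10 to phenols at the Lewis-acidic cobalt, attack at the wrong oxirane carbon, and low enantioselectivity. The fallback sets out from 10 and comes back at 13. It opens 10 without a chiral catalyst (nBu4N benzoate and PhCO2H buffer, THF, 0 °C). This gives the racemate, that is 13 together with its enantiomer [(5S,6S)-5-(benzoyloxy)-6-hydroxycyclohexa-1,3-dien-1-yl]methyl benzoate F1. The two are separated by preparative chiral SFC (amylose tris(3,5-dimethylphenylcarbamate) phase, CO2/iPrOH). Stereocontrol is thus replaced by resolution, at the cost of a 50 % ceiling.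

**Most likely to fail, 2: step 4.** In the major dibromide the C–Br next to C1 may lack an anti-periplanar C1–H, and the arene oxide is acid-sensitive on isolation. The fallback sets out from 6 and comes back at 10.
- Mono-epoxidation of 6 (mCPBA 1.0 equiv, NaHCO3, CH2Cl2, 0 °C) gives (7-oxabicyclo[4.1.0]hept-3-en-2-yl)methyl benzoate F2.
- Wohl–Ziegler bromination (NBS, AIBN cat., PhCF3, 80 °C) gives the allylic bromide (5-bromo-7-oxabicyclo[4.1.0]hept-3-en-2-yl)methyl benzoate F3, together with its allylic isomers, 9 among them.
- DBU in THF at 0 °C then gives 10. The bromide is allylic from the start, the isomers interconvert by bromide SN2', and each can reach the diene by 1,2- or 1,4-elimination.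

**Most likely to fail, 3: step 1.** Anion 4 can lose LiH to give benzene, and formaldehyde may add at a terminal carbon or oligomerise. The fallback sets out from 12 and comes back at 6.
- Birch reduction of 12 (Na, liquid NH3, EtOH, −78 °C; NH4Cl) gives cyclohexa-2,5-diene-1-carboxylic acid F4.
- LiAlH4 in Et2O at 0 °C gives (cyclohexa-2,5-dien-1-yl)methanol F5.
- Benzoylation with 3 (pyridine, CH2Cl2, 0 °C) gives 6.

## Further compounds

F1 | step 5 | [(5S,6S)-5-(benzoyloxy)-6-hydroxycyclohexa-1,3-dien-1-yl]methyl benzoate (enantiomer of 13) | O=C(OCC1=CC=C[C@H](OC(=O)c2ccccc2)[C@H]1O)c1ccccc1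
F2 | step 4 | (7-oxabicyclo[4.1.0]hept-3-en-2-yl)methyl benzoate (racemic, both epimers) | O=C(OCC1C=CCC2OC12)c1ccccc1
F3 | step 4 | (5-bromo-7-oxabicyclo[4.1.0]hept-3-en-2-yl)methyl benzoate (racemic, epimer mixture) | O=C(OCC1C=CC(Br)C2OC12)c1ccccc1
F4 | step 1 | cyclohexa-2,5-diene-1-carboxylic acid | OC(=O)C1C=CCC=C1
F5 | step 1 | (cyclohexa-2,5-dien-1-yl)methanol | OCC1C=CCC=C1
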